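**Assumption:** the target has no stereocentre (an achiral isoflavone), so no enantiocontrol is needed; the one carbinol stereocentre that appears transiently at C3 is formed racemic and is destroyed in the same step. MOM = methoxymethyl. 2,3-Dihydroxy-4-methoxybenzaldehyde and methyl 3-hydroxy-4,5-dimethoxybenzoate are taken as catalogue compounds.

## Retrosynthetic overview

1. Target ⇐ acid-induced loss of water and of three MOM groups from a racemic 3-aryl-3-hydroxychroman-4-one (C2=C3 formed last).
2. Ring C (the only ring made) and the C3–C4 bond ⇐ carbene-catalysed intramolecular crossed benzoin: the ring-A aldehyde carbon, turned into an acyl anion equivalent, attacks the tethered ring-B aryl ketone carbonyl.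
3. Keto-aldehyde ⇐ O-alkylation of a ring-A salicylaldehyde with a ring-B α-chloroketone (O1–C2 bond).
4. Salicylaldehyde ⇐ 2,3-dihydroxy-4-methoxybenzaldehyde (MOM protection, Baeyer–Villiger to the phenol, ortho-formylation); chloroketone ⇐ methyl 3-hydroxy-4,5-dimethoxybenzoate (MOM protection, chloromethyllithium homologation).
5. Rings A and B are bought intact; ring C closes in the final step.

## Route

**Step 1**
Reactants: 1 2,3-dihydroxy-4-methoxybenzaldehyde
Product: 2 4-methoxy-2,3-bis(methoxymethoxy)benzaldehyde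
Conditions: MOMCl (3 equiv), iPr2NEt (4 equiv), CH2Cl2, 0 °C to rt
Reagents that add atoms: chloromethyl methyl ether (MOMCl), COCCl
Why: MOM protection (O-alkylation of the phenols by a highly electrophilic α-chloro ether under amine base) caps both catechol hydroxyls, including the chelated 2-OH; no stereocentre is formed.

**Step 2**
Reactants: 2 4-methoxy-2,3-bis(methoxymethoxy)benzaldehyde
Product: 4 4-methoxy-2,3-bis(methoxymethoxy)phenol, via aryl formate 3 (not isolated)
Conditions: mCPBA (1.3 equiv), CH2Cl2, 0 °C to rt; then K2CO3 (cat.), MeOH, rt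
Reagents that add atoms: mCPBA, O=C(OO)c1cccc(Cl)c1
Why: Baeyer–Villiger (Dakin-type) oxidation, in which the electron-rich ortho/para-alkoxylated aryl group migrates in the Criegee intermediate to give the aryl formate, which mild methanolysis cleaves while the MOM ethers survive.

**Step 3**
Reactants: 4 4-methoxy-2,3-bis(methoxymethoxy)phenol
Product: 6 2-hydroxy-5-methoxy-3,4-bis(methoxymethoxy)benzaldehyde, via salicyl alcohol 5 (not isolated)
Conditions: MgCl2 (2 equiv), Et3N (4 equiv), (CH2O)n (6 equiv), MeCN, reflux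
Reagents that add atoms: paraformaldehyde (as formaldehyde), C=O
Why: Magnesium-mediated ortho-formylation (Casnati–Skattebøl), in which the magnesium phenoxide delivers formaldehyde only to the single free ortho carbon and a second formaldehyde oxidises the salicyl alcohol by hydride transfer; the basic medium spares the MOM ethers.

**Step 4**
Reactants: 7 methyl 3-hydroxy-4,5-dimethoxybenzoate
Product: 8 methyl 3,4-dimethoxy-5-(methoxymethoxy)benzoate
Conditions: MOMCl (1.5 equiv), iPr2NEt (2 equiv), CH2Cl2, 0 °C to rt
Reagents that add atoms: chloromethyl methyl ether (MOMCl), COCCl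
Why: MOM protection of the single phenol, so that it cannot be deprotonated by the carbenoid in step 5 or compete as a nucleophile in step 6.

**Step 5**
Reactants: 8 methyl 3,4-dimethoxy-5-(methoxymethoxy)benzoate
Product: 10 2-chloro-1-[3,4-dimethoxy-5-(methoxymethoxy)phenyl]ethan-1-one, via lithium hemiketal alkoxide 9 (not isolated)
Conditions: ClCH2I (2 equiv), MeLi·LiBr (1.8 equiv, slow addition), THF, −78 °C; AcOH quench at −78 °C
Reagents that add atoms: chloroiodomethane, ClCI
Why: Carbenoid homologation, in which chloromethyllithium made in situ by iodine–lithium exchange adds once to the ester to give a tetrahedral alkoxide that is stable at −78 °C and collapses to the α-chloroketone only on quench, which prevents over-addition.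

**Step 6**
Reactants: 6 2-hydroxy-5-methoxy-3,4-bis(methoxymethoxy)benzaldehyde; 10 2-chloro-1-[3,4-dimethoxy-5-(methoxymethoxy)phenyl]ethan-1-one
Product: 11 2-{2-[3,4-dimethoxy-5-(methoxymethoxy)phenyl]-2-oxoethoxy}-5-methoxy-3,4-bis(methoxymethoxy)benzaldehyde
Conditions: K2CO3 (1.5 equiv), KI (10 mol %), DMF, rt
Reagents that add atoms: none
Why: Williamson ether synthesis (SN2 of the phenoxide on a primary α-halo ketone, with iodide catalysis), run at room temperature so that the product does not go on to Rap–Stoermer aldol closure to a 2-aroylbenzofuran.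

**Step 7**
Reactants: 11 2-{2-[3,4-dimethoxy-5-(methoxymethoxy)phenyl]-2-oxoethoxy}-5-methoxy-3,4-bis(methoxymethoxy)benzaldehyde
Product: 14 7,8-dihydroxy-3-(3-hydroxy-4,5-dimethoxyphenyl)-6-methoxy-4H-chromen-4-one, via tris-MOM 3-hydroxychroman-4-one 12 (not isolated), via free 3-hydroxychroman-4-one 13 (not isolated)
Conditions: 2-(pentafluorophenyl)-6,7-dihydro-5H-pyrrolo[2,1-c][1,2,4]triazol-2-ium tetrafluoroborate (10 mol %), Et3N (20 mol %), THF, rt to 40 °C, N2; then 3 M HCl in MeOH, 60 °C, N2
Reagents that add atoms: none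
Why: N-heterocyclic-carbene-catalysed intramolecular crossed aldehyde–ketone benzoin, in which the carbene turns the aldehyde carbon into a nucleophilic Breslow intermediate (acyl anion equivalent) that adds 6-exo-trig to the tethered aryl ketone carbonyl to close ring C as a racemic tertiary carbinol, after which methanolic HCl removes the MOM acetals and ionises the benzylic carbinol for E1 loss of water to the conjugated γ-pyrone, erasing the only stereocentre.

## Compound list

1 | 2,3-dihydroxy-4-methoxybenzaldehyde | O=Cc1ccc(OC)c(O)c1O | starting material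
2 | 4-methoxy-2,3-bis(methoxymethoxy)benzaldehyde | O=Cc1ccc(OC)c(OCOC)c1OCOC | intermediate
3 | 4-methoxy-2,3-bis(methoxymethoxy)phenyl formate | O=COc1ccc(OC)c(OCOC)c1OCOC | intermediate (not isolated)
4 | 4-methoxy-2,3-bis(methoxymethoxy)phenol | Oc1ccc(OC)c(OCOC)c1OCOC | intermediate
5 | 2-(hydroxymethyl)-4-methoxy-5,6-bis(methoxymethoxy)phenol (as its magnesium salt) | OCc1cc(OC)c(OCOC)c(OCOC)c1O | intermediate (not isolated)
6 | 2-hydroxy-5-methoxy-3,4-bis(methoxymethoxy)benzaldehyde | O=Cc1cc(OC)c(OCOC)c(OCOC)c1O | intermediate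
7 | methyl 3-hydroxy-4,5-dimethoxybenzoate | COC(=O)c1cc(O)c(OC)c(OC)c1 | starting material
8 | methyl 3,4-dimethoxy-5-(methoxymethoxy)benzoate | COC(=O)c1cc(OCOC)c(OC)c(OC)c1 | intermediate
9 | lithium 2-chloro-1-[3,4-dimethoxy-5-(methoxymethoxy)phenyl]-1-methoxyethan-1-olate (racemic) | [Li+].[O-]C(OC)(CCl)c1cc(OCOC)c(OC)c(OC)c1 | intermediate (not isolated)
10 | 2-chloro-1-[3,4-dimethoxy-5-(methoxymethoxy)phenyl]ethan-1-one | O=C(CCl)c1cc(OCOC)c(OC)c(OC)c1 | intermediate
11 | 2-{2-[3,4-dimethoxy-5-(methoxymethoxy)phenyl]-2-oxoethoxy}-5-methoxy-3,4-bis(methoxymethoxy)benzaldehyde | O=Cc1cc(OC)c(OCOC)c(OCOC)c1OCC(=O)c1cc(OCOC)c(OC)c(OC)c1 | intermediate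
12 | 3-[3,4-dimethoxy-5-(methoxymethoxy)phenyl]-3-hydroxy-6-methoxy-7,8-bis(methoxymethoxy)-2,3-dihydro-4H-chromen-4-one (racemic) | O=C1c2cc(OC)c(OCOC)c(OCOC)c2OCC1(O)c1cc(OCOC)c(OC)c(OC)c1 | intermediate (not isolated)
13 | 3,7,8-trihydroxy-3-(3-hydroxy-4,5-dimethoxyphenyl)-6-methoxy-2,3-dihydro-4H-chromen-4-one (racemic) | O=C1c2cc(OC)c(O)c(O)c2OCC1(O)c1cc(O)c(OC)c(OC)c1 | intermediate (not isolated)
14 | 7,8-dihydroxy-3-(3-hydroxy-4,5-dimethoxyphenyl)-6-methoxy-4H-chromen-4-one | COc1cc2c(=O)c(-c3cc(O)c(OC)c(OC)c3)coc2c(O)c1O | target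

## Step count and risks

Total steps: 7 (the carbene/acid sequence of step 7 is run in one flask). Longest linear sequence: 5 steps (steps 1, 2, 3, 6, 7; 1 → 2 → 4 → 6 → 11 → 14).

**Step 7 (most likely to fail).** The carbene stage can lose material to base-mediated aldol closure. The acid stage asks for E1 ionisation next to a carbonyl, which may be slow or divert to α-ketol rearrangement. The fallback sets out from 12 and comes back at 14. The reaction is stopped after the carbene stage and 12 is isolated. It is treated with SOCl2 and pyridine in CH2Cl2 at 0 °C to rt, so that the tertiary alcohol leaves as a chlorosulfite by base-mediated elimination, with no free cation, giving 3-[3,4-dimethoxy-5-(methoxymethoxy)phenyl]-6-methoxy-7,8-bis(methoxymethoxy)-4H-chromen-4-one F1. The MOM groups are then removed with 3 M HCl in MeOH at rt to give 14.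

**Step 6.** The hindered, chelated phenol may need heating, and the product can then close to a 2-aroylbenzofuran (Rap–Stoermer). The fallback sets out from 10 and 6 and comes back at 11; it removes the enolisable ketone during ether formation. NaBH4 in MeOH at 0 °C reduces 10 to 2-chloro-1-[3,4-dimethoxy-5-(methoxymethoxy)phenyl]ethan-1-ol F2. With K2CO3 in DMF at 70 °C this closes to 2-[3,4-dimethoxy-5-(methoxymethoxy)phenyl]oxirane F3, formed in the flask. The phenoxide of 6 opens it at the terminal carbon to give 2-{2-[3,4-dimethoxy-5-(methoxymethoxy)phenyl]-2-hydroxyethoxy}-5-methoxy-3,4-bis(methoxymethoxy)benzaldehyde F4. Dess–Martin periodinane in CH2Cl2 oxidises the secondary alcohol to the ketone 11.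

**Step 5.** The carbenoid is thermally fragile and can add twice to the ester. The fallback sets out from 8 and comes back at 10; it replaces the carbenoid with a sulfur ylide acylation. Ester 8 is heated with trimethylsulfoxonium iodide (Me3S(O)I) and KOtBu in THF at reflux to give dimethylsulfoxonium 2-[3,4-dimethoxy-5-(methoxymethoxy)phenyl]-2-oxoethylide F5. LiCl and MsOH (1.05 equiv) in THF at 65 °C protonate the ylide, and chloride displaces dimethyl sulfoxide to give 10. The acid is consumed by the ylide, which protects the MOM ether.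

## Further compounds

F1 | step 7 | 3-[3,4-dimethoxy-5-(methoxymethoxy)phenyl]-6-methoxy-7,8-bis(methoxymethoxy)-4H-chromen-4-one | COCOc1cc(-c2coc3c(OCOC)c(OCOC)c(OC)cc3c2=O)cc(OC)c1OC
F2 | step 6 | 2-chloro-1-[3,4-dimethoxy-5-(methoxymethoxy)phenyl]ethan-1-ol (racemic) | OC(CCl)c1cc(OCOC)c(OC)c(OC)c1
F3 | step 6 | 2-[3,4-dimethoxy-5-(methoxymethoxy)phenyl]oxirane (racemic) | C1OC1c1cc(OCOC)c(OC)c(OC)c1
F4 | step 6 | 2-{2-[3,4-dimethoxy-5-(methoxymethoxy)phenyl]-2-hydroxyethoxy}-5-methoxy-3,4-bis(methoxymethoxy)benzaldehyde (racemic) | O=Cc1cc(OC)c(OCOC)c(OCOC)c1OCC(O)c1cc(OCOC)c(OC)c(OC)c1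
F5 | step 5 | dimethylsulfoxonium 2-[3,4-dimethoxy-5-(methoxymethoxy)phenyl]-2-oxoethylide | CS(C)(=O)=CC(=O)c1cc(OCOC)c(OC)c(OC)c1
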